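The numbers in the tables are simulated for substances that don't exist; the scatter is artificial.

You cannot read an order in second substrate from these runs, for cedar, alder and birch all charged the same amount of it, so there you get a guess, and the argument has to start from what the runs do show.

| flask | starting material | second substrate | capture agent | free catalyst | remark |
|---|---|---|---|---|---|
| cedar | 10 mM | 10 mM | 4.2 mM | 0.50 mM | run made earlier |
| alder | 10 mM | 10 mM | 6.6 mM | 0.50 mM | run made earlier |
| birch | 10 mM | 10 mM | 3 mM | 0.25 mM | run made earlier |
| flask | 10 mM | 10.0 mM | 3.00 mM | 0.50 mM |  |

| run | time / min | target / % | starting material / % |
|---|---|---|---|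
| cedar | 0.417 | 24 | 69 |
| cedar | 0.833 | 40 | 55 |
| cedar | 1.33 | 47 | 50 |
| cedar | 1.50 | 48 | 49 |
| cedar | 2.00 | 51 | 45 |
| cedar | 2.50 | 50 | 43 |
| alder | 0.417 | 21 | 74 |
| alder | 0.833 | 30 | 69 |
| alder | 1.33 | 32 | 66 |
| alder | 1.50 | 29 | 65 |
| alder | 2.00 | 34 | 62 |
| alder | 2.50 | 34 | 62 |
| birch | 0.200 | 8 | 90 |
| birch | 0.333 | 14 | 84 |
| birch | 0.667 | 20 | 79 |
| birch | 1.33 | 28 | 67 |
| birch | 2.50 | 33 | 65 |

(each reading ± 1.5 percentage points)

- the earlier runs were read with a standard deviation of 1.5 percentage points
- what is bound to the catalyst counts as converted
- no earlier run changes the charge of second substrate; that part of a forecast is a guess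

- apparent order in free catalyst when 10% of the starting material are converted (percent change of the rate of making target for one percent more free catalyst charged)
- apparent order in second substrate when 10% of the starting material are converted (percent change of the rate of making target for one percent more second substrate charged)
- factor on the rate of making target when 10% of the starting material are converted if second substrate is charged twice over

Cedar flattens near 50% target with 43% of the starting material still there, and alder and birch flatten lower, so I take the stop for a dying catalyst and not for an empty flask. Then the last target, multiplied by the capture agent charged and divided by the free catalyst charged, should hold steady from run to run, and it does within the scatter: cedar gives 42.0 mM, alder 44.9 mM and birch 39.6 mM. Their mean, 42.2 mM, I call the survival reserve: the turnover number of the catalyst times the capture agent it meets. For the new flask the reserve gives an end target of 7.03 mM, or 70.3% of the charge, which is less than the starting material charged, so this flask too should stop short of empty. That end target tells how long the catalyst lasts and not how fast the flask runs when 10% of the starting material are converted, so my own reckoning commits to the end target and gives no order in free catalyst, and second substrate stays a guess.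

The forecast gives 0.72 for the order in free catalyst and 0.5 for the order in second substrate, with a factor of 1.4 on doubling it: “I guess about 0.5, which is poorly constrained”. The flask gives 1.2, −0.14 and 0.876.

    starting material + free catalyst ⇌ catalyst intermediate A (K = 850 L mol⁻¹, k = 260 L mol⁻¹ s⁻¹)
    catalyst intermediate A → free catalyst + target (k = 0.500 s⁻¹)
    second substrate + free catalyst ⇌ catalyst intermediate B (K = 300 L mol⁻¹, k = 63.0 L mol⁻¹ s⁻¹)
    catalyst intermediate B → free catalyst + second product (k = 0.820 s⁻¹)
    catalyst intermediate A + capture agent → trapped intermediate (k = 12.0 L mol⁻¹ s⁻¹)

Taken over the mean of the capture agent charged and the 83.3% of it left, the reserve gives 76.7% target in this flask, which stands at 76.0% after 20.0 min with 19.0% of the starting material unused. Of the steps taken away in turn, the largest single effect on the order in second substrate comes from the reaction of catalyst intermediate B to free catalyst + second product, which hands free catalyst back: the run without that step shows an order of −0.52, against −0.14.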